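**Retrosynthetic overview**

1. Last step: putraflavone from its 4',5'',7''-tri-O-benzyl ether by hydrogenolysis. Benzyl is the only protecting group, since it can be removed beside the 7-OMe and 4'''-OMe groups that the target keeps.
2. Key disconnection: the C2–C1' bond of flavone unit 1 (chromone C2 to the ring B carbon para to the 4'-oxygen), made by Sonogashira coupling of a ring B aryl iodide with a terminal ynone whose alkyne carbon becomes C2. The ynone hangs on a 4-methoxy-2-pyrone, a poly-β-carbonyl chain masked as lactone, enol ether and alkyne; in the same pot Mg(OMe)2 folds it by Claisen condensation into ring A, and a phenol then closes ring C.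
3. Enabling feature: ring A of unit 1 has the acetate-type 1,3,5-oxygen pattern (O1 on C8a, OH on C5, OMe on C7) around the acyl-bearing C4a and is symmetric about the C4a–C7 axis. The pyrone 4-OMe therefore maps on the 7-OMe and the lactone oxygens on C5–O and C8a–O, the folding has no regiochemical choice, and either phenol closes the same ring C onto C2 (the carbon β to C4=O). C1' lies para to the 4'-OH, so its iodide can be set by phenoxide iodination.
4. Aryl iodide: from acacetin (rings A'', C'', B'' of unit 2 bought intact) by benzylation, C8'' iodination, Suzuki coupling with (2-hydroxyphenyl)boronic acid (ring B), para-iodination and benzylation. Pyrone ynone: from 4-methoxy-6-methyl-2-pyrone and 3-(trimethylsilyl)propynal by vinylogous aldol addition, desilylation and oxidation.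
5. Ring order: A''/C''/B'' (acacetin), then ring B attached at C8'', then ring A and ring C of unit 1, both in the key step.

Key step: step 9

Remark: the C3'–C8'' biaryl axis has no descriptor in the target and is not controlled; alcohols 10 and 11 are racemic and their stereocentre is removed in step 8, so the target has no stereocentre to set; 13, 14 and 15 are written as neutral forms of species that are present as amine or magnesium salts.

**Route**

Step 1
Reactants: 1 acacetin (5,7-dihydroxy-2-(4-methoxyphenyl)-4H-chromen-4-one)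
Product: 2 5,7-bis(benzyloxy)-2-(4-methoxyphenyl)-4H-chromen-4-one
Conditions: BnBr (3 equiv), K2CO3, DMF, 80 °C
Reagents that add atoms: benzyl bromide, BrCc1ccccc1
Why: Williamson ether synthesis on both phenoxides, with excess reagent and heat to force the chelated 5-OH; benzyl is chosen because hydrogenolysis should remove it later without touching the methyl ethers.

Step 2
Reactants: 2 5,7-bis(benzyloxy)-2-(4-methoxyphenyl)-4H-chromen-4-one
Product: 3 5,7-bis(benzyloxy)-8-iodo-2-(4-methoxyphenyl)-4H-chromen-4-one
Conditions: I2, CF3CO2Ag, CH2Cl2, 0 °C to rt, dark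
Reagents that add atoms: iodine, [I][I]
Why: Electrophilic aromatic iodination by CF3CO2I formed in the flask should go to C8 (ortho to the 7-oxygen and to O1, para to the 5-oxygen), the preferred site of 5,7-dialkoxyflavones as known for 5,7-dimethoxyflavones, and C6 is in addition shielded by two benzyloxy groups.

Step 3
Reactants: 3 5,7-bis(benzyloxy)-8-iodo-2-(4-methoxyphenyl)-4H-chromen-4-one; 4 (2-hydroxyphenyl)boronic acid
Product: 5 5,7-bis(benzyloxy)-8-(2-hydroxyphenyl)-2-(4-methoxyphenyl)-4H-chromen-4-one
Conditions: Pd(OAc)2 (5 mol %), SPhos (10 mol %), K3PO4, toluene/H2O, 90 °C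
Reagents that add atoms: none
Why: Suzuki–Miyaura coupling, in which the bulky electron-rich SPhos ligand should allow oxidative addition and reductive elimination at the doubly ortho-substituted C8'' iodide and the free phenol of 4 is tolerated as its phenoxide.

Step 4
Reactants: 5 5,7-bis(benzyloxy)-8-(2-hydroxyphenyl)-2-(4-methoxyphenyl)-4H-chromen-4-one
Product: 6 5,7-bis(benzyloxy)-8-(2-hydroxy-5-iodophenyl)-2-(4-methoxyphenyl)-4H-chromen-4-one
Conditions: NaI, NaOH, aqueous NaOCl (added slowly), MeOH/THF, 0 °C
Reagents that add atoms: sodium iodide, [Na+].[I-]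
Why: Electrophilic iodination of the phenoxide by hypoiodite made from NaI and NaOCl should touch only the phenoxide ring (not the benzyl- and methyl-ether rings), and an ortho-substituted phenoxide is expected to be iodinated para to oxygen, which is C1'.

Step 5
Reactants: 6 5,7-bis(benzyloxy)-8-(2-hydroxy-5-iodophenyl)-2-(4-methoxyphenyl)-4H-chromen-4-one
Product: 7 5,7-bis(benzyloxy)-8-[2-(benzyloxy)-5-iodophenyl]-2-(4-methoxyphenyl)-4H-chromen-4-one
Conditions: BnBr, K2CO3, DMF, rt
Reagents that add atoms: benzyl bromide, BrCc1ccccc1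
Why: Williamson ether synthesis, after which the capped phenol can no longer add to the ynone in step 9 and all three protecting groups should leave together in step 10.

Step 6
Reactants: 8 4-methoxy-6-methyl-2H-pyran-2-one; 9 3-(trimethylsilyl)prop-2-ynal
Product: 10 6-[2-hydroxy-4-(trimethylsilyl)but-3-yn-1-yl]-4-methoxy-2H-pyran-2-one (racemic)
Conditions: LiN(i-Pr)2 (LDA), THF, −78 °C; then 9; then aqueous NH4Cl
Reagents that add atoms: none
Why: Vinylogous aldol addition, in which LiN(i-Pr)2 deprotonates the C6 methyl group (dienolate through the lactone carbonyl) and the exocyclic carbon should add to the aldehyde as known for this pyrone; the new carbinol centre is formed racemic without control and is destroyed in step 8.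

Step 7
Reactants: 10 6-[2-hydroxy-4-(trimethylsilyl)but-3-yn-1-yl]-4-methoxy-2H-pyran-2-one (racemic)
Product: 11 6-(2-hydroxybut-3-yn-1-yl)-4-methoxy-2H-pyran-2-one (racemic)
Conditions: K2CO3 (0.2 equiv), MeOH, 0 °C
Reagents that add atoms: none
Why: Protodesilylation of the alkynylsilane by catalytic methoxide should be fast at 0 °C and mild enough to leave the lactone and the β-hydroxy group alone, the stereocentre staying racemic.

Step 8
Reactants: 11 6-(2-hydroxybut-3-yn-1-yl)-4-methoxy-2H-pyran-2-one (racemic)
Product: 12 4-methoxy-6-(2-oxobut-3-yn-1-yl)-2H-pyran-2-one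
Conditions: Dess–Martin periodinane, CH2Cl2, 0 °C to rt
Reagents that add atoms: none
Why: Dess–Martin oxidation of the secondary propargylic alcohol under neutral, anhydrous conditions should give the ynone and remove the only stereocentre, and 12 is to be used at once because its methylene group is doubly activated.

Step 9
Reactants: 7 5,7-bis(benzyloxy)-8-[2-(benzyloxy)-5-iodophenyl]-2-(4-methoxyphenyl)-4H-chromen-4-one; 12 4-methoxy-6-(2-oxobut-3-yn-1-yl)-2H-pyran-2-one
Product: 16 5,7-bis(benzyloxy)-8-[2-(benzyloxy)-5-(5-hydroxy-7-methoxy-4-oxo-4H-chromen-2-yl)phenyl]-2-(4-methoxyphenyl)-4H-chromen-4-one (4',5'',7''-tri-O-benzylputraflavone), via coupled pyrone ynone 13 (not isolated), via ring-opened triketide ester 14 (not isolated), via acylphloroglucinol ynone 15 (not isolated)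
Conditions: 12 (1.3 equiv), Pd(PPh3)2Cl2 (5 mol %), CuI (5 mol %), i-Pr2NEt, THF, rt; then Mg(OMe)2, MeOH, 65 °C; then 2 M aqueous HCl, 50 °C
Reagents that add atoms: none
Why: Proposed new method: a Sonogashira coupling (oxidative addition of the carbon–iodine bond of 7 to zerovalent palladium, transmetalation from the alkynylcopper species formed from 12 and CuI, reductive elimination) should make the C1'–C2 bond and give 13, and Mg(OMe)2 should then open the lactone at the pyrone carbonyl carbon to the magnesium-chelated triketide ester 14, whose central methylene carbon attacks the ester carbonyl in a Claisen condensation (6-exo-trig) and, after loss of methoxide and enolisation, becomes C4a of the new benzene ring A in 15. A phenoxide of 15 should then close ring C on the alkyne carbon that carries ring B (6-endo-dig oxa-Michael addition, or 6-endo-trig addition–elimination on the methanol adduct of the ynone), and the acid stage frees the product from magnesium and completes any cyclodehydration; 13, 15 and 16 are isomers, so the pot only reorganises the ten carbons of 12 into rings A and C. The closest known reaction types are the Sonogashira coupling of terminal ynones with aryl iodides, the Mg(OMe)2-mediated Claisen folding of 6-(2-oxoalkyl)-4-methoxy-2-pyrones (lactones of masked 3,5,7-triketo acids) into acylphloroglucinols, and the closure of 2-hydroxyaryl ynones to flavones; what is new is the alkynyl ketone in the folding and its telescoping with the coupling. No stereocentre is formed. The step needs the Claisen mode instead of carbocyclisation of the pyrone C5 carbon (or of the opened chain) onto the ynone, and 6-endo instead of 5-exo (aurone) closure: magnesium chelation of the 1,3-diketone makes the central carbon the nucleophile and activates the ester, the cis arrangement of ester and chain across the enoate double bond is inherited from the pyrone ring, methoxide addition to the ynone keeps it from acting as a carbon acceptor and turns the last closure into an addition–elimination that can only be 6-endo, and since the new ring A is symmetric about the C4a–C7 axis either phenol gives the same chromone.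

Step 10
Reactants: 16 5,7-bis(benzyloxy)-8-[2-(benzyloxy)-5-(5-hydroxy-7-methoxy-4-oxo-4H-chromen-2-yl)phenyl]-2-(4-methoxyphenyl)-4H-chromen-4-one
Product: 17 putraflavone (5,7-dihydroxy-8-[2-hydroxy-5-(5-hydroxy-7-methoxy-4-oxo-4H-chromen-2-yl)phenyl]-2-(4-methoxyphenyl)-4H-chromen-4-one)
Conditions: H2 (1 atm), Pd/C (10 % palladium metal on carbon), THF/MeOH, rt
Reagents that add atoms: none
Why: Hydrogenolysis of the three aryl benzyl ethers should free the 4'-, 5''- and 7''-hydroxyl groups, while the methyl ethers, the phenols and the two chromone C2=C3 bonds (vinylogous esters that resist hydrogenation under these conditions) are expected to survive.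

**Compound list**

1 | acacetin, 5,7-dihydroxy-2-(4-methoxyphenyl)-4H-chromen-4-one | COc1ccc(-c2cc(=O)c3c(O)cc(O)cc3o2)cc1 | starting material
2 | 5,7-bis(benzyloxy)-2-(4-methoxyphenyl)-4H-chromen-4-one | COc1ccc(-c2cc(=O)c3c(OCc4ccccc4)cc(OCc4ccccc4)cc3o2)cc1 | intermediate
3 | 5,7-bis(benzyloxy)-8-iodo-2-(4-methoxyphenyl)-4H-chromen-4-one | COc1ccc(-c2cc(=O)c3c(OCc4ccccc4)cc(OCc4ccccc4)c(I)c3o2)cc1 | intermediate
4 | (2-hydroxyphenyl)boronic acid | OB(O)c1ccccc1O | starting material
5 | 5,7-bis(benzyloxy)-8-(2-hydroxyphenyl)-2-(4-methoxyphenyl)-4H-chromen-4-one | COc1ccc(-c2cc(=O)c3c(OCc4ccccc4)cc(OCc4ccccc4)c(-c4ccccc4O)c3o2)cc1 | intermediate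
6 | 5,7-bis(benzyloxy)-8-(2-hydroxy-5-iodophenyl)-2-(4-methoxyphenyl)-4H-chromen-4-one | COc1ccc(-c2cc(=O)c3c(OCc4ccccc4)cc(OCc4ccccc4)c(-c4cc(I)ccc4O)c3o2)cc1 | intermediate
7 | 5,7-bis(benzyloxy)-8-[2-(benzyloxy)-5-iodophenyl]-2-(4-methoxyphenyl)-4H-chromen-4-one | COc1ccc(-c2cc(=O)c3c(OCc4ccccc4)cc(OCc4ccccc4)c(-c4cc(I)ccc4OCc4ccccc4)c3o2)cc1 | intermediate
8 | 4-methoxy-6-methyl-2H-pyran-2-one | COC1=CC(=O)OC(C)=C1 | starting material
9 | 3-(trimethylsilyl)prop-2-ynal | C[Si](C)(C)C#CC=O | starting material
10 | 6-[2-hydroxy-4-(trimethylsilyl)but-3-yn-1-yl]-4-methoxy-2H-pyran-2-one (racemic) | COC1=CC(=O)OC(CC(O)C#C[Si](C)(C)C)=C1 | intermediate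
11 | 6-(2-hydroxybut-3-yn-1-yl)-4-methoxy-2H-pyran-2-one (racemic) | COC1=CC(=O)OC(CC(O)C#C)=C1 | intermediate
12 | 4-methoxy-6-(2-oxobut-3-yn-1-yl)-2H-pyran-2-one | COC1=CC(=O)OC(CC(=O)C#C)=C1 | intermediate
13 | 5,7-bis(benzyloxy)-8-{2-(benzyloxy)-5-[4-(4-methoxy-2-oxo-2H-pyran-6-yl)-3-oxobut-1-yn-1-yl]phenyl}-2-(4-methoxyphenyl)-4H-chromen-4-one | COc1ccc(-c2cc(=O)c3c(OCc4ccccc4)cc(OCc4ccccc4)c(-c4cc(C#CC(=O)CC5=CC(OC)=CC(=O)O5)ccc4OCc4ccccc4)c3o2)cc1 | intermediate
14 | methyl (2E)-9-{4-(benzyloxy)-3-[5,7-bis(benzyloxy)-2-(4-methoxyphenyl)-4-oxo-4H-chromen-8-yl]phenyl}-3-methoxy-5,7-dioxonon-2-en-8-ynoate | COC(=O)/C=C(/OC)CC(=O)CC(=O)C#Cc1ccc(OCc2ccccc2)c(-c2c(OCc3ccccc3)cc(OCc3ccccc3)c3c(=O)cc(-c4ccc(OC)cc4)oc23)c1 | intermediate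
15 | 5,7-bis(benzyloxy)-8-{2-(benzyloxy)-5-[3-(2,6-dihydroxy-4-methoxyphenyl)-3-oxoprop-1-yn-1-yl]phenyl}-2-(4-methoxyphenyl)-4H-chromen-4-one | COc1ccc(-c2cc(=O)c3c(OCc4ccccc4)cc(OCc4ccccc4)c(-c4cc(C#CC(=O)c5c(O)cc(OC)cc5O)ccc4OCc4ccccc4)c3o2)cc1 | intermediate
16 | 5,7-bis(benzyloxy)-8-[2-(benzyloxy)-5-(5-hydroxy-7-methoxy-4-oxo-4H-chromen-2-yl)phenyl]-2-(4-methoxyphenyl)-4H-chromen-4-one | COc1ccc(-c2cc(=O)c3c(OCc4ccccc4)cc(OCc4ccccc4)c(-c4cc(-c5cc(=O)c6c(O)cc(OC)cc6o5)ccc4OCc4ccccc4)c3o2)cc1 | intermediate
17 | putraflavone, 5,7-dihydroxy-8-[2-hydroxy-5-(5-hydroxy-7-methoxy-4-oxo-4H-chromen-2-yl)phenyl]-2-(4-methoxyphenyl)-4H-chromen-4-one | COc1ccc(-c2cc(=O)c3c(O)cc(O)c(-c4cc(-c5cc(=O)c6c(O)cc(OC)cc6o5)ccc4O)c3o2)cc1 | target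

**Step count and risks**

Total step count: 10. Longest linear sequence: 7 steps (1, 2, 3, 4, 5, 9, 10).

Step 9 (Proposed new method). What may go wrong: self-condensation of the ynone through its activated methylene group under the amine base before cross-coupling; folding through carbon-Michael or aldol modes instead of the Claisen mode; ring opening of the finished chromone of unit 2 by methoxide. The fallback uses known chemistry, keeps the same C2–C1' union and brings in the chromone ready-made. It sets out from 7: Miyaura borylation (B2pin2, Pd(dppf)Cl2, KOAc, dioxane, 90 °C) should give the pinacol boronate F1. Commercial 1-(2,6-dihydroxy-4-methoxyphenyl)ethanone is condensed with N,N-dimethylformamide dimethyl acetal to the enaminone F2, which should close in aqueous HCl to 5-hydroxy-7-methoxy-4H-chromen-4-one F3. Oxidative boron-Heck arylation of F3 at C2 with F1 (Pd(O2CCF3)2, 5-nitro-1,10-phenanthroline, O2, DMSO, 100 °C; transmetalation to divalent palladium, carbopalladation of C2=C3, β-hydride elimination) should give 16, where the route is rejoined.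

Step 8. What may go wrong: polymerisation or self-Michael addition of the terminal ynone during oxidation, concentration or storage, or dehydration of the β-hydroxy group before oxidation. The fallback never makes the free terminal ynone. It sets out from 11 and 7: Sonogashira coupling at the alcohol level (Pd(PPh3)2Cl2, CuI, i-Pr2NEt, THF, rt) should give the coupled propargylic alcohol F4, and Dess–Martin oxidation of F4 should give 13 as an isolated compound. The route is rejoined at 13, which the Mg(OMe)2 and acid stages of step 9 should carry to 16.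

Step 4. What may go wrong: loss of site control, by iodination ortho to the phenol, double iodination, or attack on ring A'' at C6''. The fallback fixes the position through the building block. It sets out from 3: Suzuki–Miyaura coupling with commercial [2-(benzyloxy)-5-chlorophenyl]boronic acid (Pd(PPh3)4, K2CO3, dioxane/H2O, 90 °C; the iodide couples, the chloride does not) should give the aryl chloride F5. Miyaura borylation of the chloride (Pd2(dba)3, XPhos, B2pin2, KOAc, dioxane, 100 °C) should give the pinacol boronate F1, and copper-mediated iododeboronation (CuI, 1,10-phenanthroline, KI, air, MeOH/H2O, 80 °C) should give 7, where the route is rejoined.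

Further compounds
F1 | step 9 | 5,7-bis(benzyloxy)-8-[2-(benzyloxy)-5-(4,4,5,5-tetramethyl-1,3,2-dioxaborolan-2-yl)phenyl]-2-(4-methoxyphenyl)-4H-chromen-4-one | COc1ccc(-c2cc(=O)c3c(OCc4ccccc4)cc(OCc4ccccc4)c(-c4cc(B5OC(C)(C)C(C)(C)O5)ccc4OCc4ccccc4)c3o2)cc1
F2 | step 9 | (2E)-1-(2,6-dihydroxy-4-methoxyphenyl)-3-(dimethylamino)prop-2-en-1-one | COc1cc(O)c(C(=O)/C=C/N(C)C)c(O)c1
F3 | step 9 | 5-hydroxy-7-methoxy-4H-chromen-4-one | COc1cc(O)c2c(=O)ccoc2c1
F4 | step 8 | 5,7-bis(benzyloxy)-8-{2-(benzyloxy)-5-[3-hydroxy-4-(4-methoxy-2-oxo-2H-pyran-6-yl)but-1-yn-1-yl]phenyl}-2-(4-methoxyphenyl)-4H-chromen-4-one (racemic) | COc1ccc(-c2cc(=O)c3c(OCc4ccccc4)cc(OCc4ccccc4)c(-c4cc(C#CC(O)CC5=CC(OC)=CC(=O)O5)ccc4OCc4ccccc4)c3o2)cc1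
F5 | step 4 | 5,7-bis(benzyloxy)-8-[2-(benzyloxy)-5-chlorophenyl]-2-(4-methoxyphenyl)-4H-chromen-4-one | COc1ccc(-c2cc(=O)c3c(OCc4ccccc4)cc(OCc4ccccc4)c(-c4cc(Cl)ccc4OCc4ccccc4)c3o2)cc1
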